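(Readings and results were computed for an exercise.)

**First count.** Count second nucleophile against substrate before anything else. We want the share of other capture product in it plus target.

| flask | substrate | first nucleophile | second nucleophile | capture agent | remark | time |
|---|---|---|---|---|---|---|
| south-west | 0.20 M | 0.19 M | 0.32 M | 0.060 M | run made earlier |  |
| flask | 0.20 M | 0.190 M | 0.210 M | 0.0600 M |  | 4.0 min |

south-west run (percent of the substrate charged)

| time / s | other capture product / % | target / % |
|---|---|---|
| 10.0 | 18.4 | 22.9 |
| 15.0 | 21.3 | 15.2 |
| 25.0 | 22.1 | 6.7 |

(standard deviation of a reading: 0.5 percentage points)

- the numbers in the tables scatter with a standard deviation of 0.5 percentage points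

* share of other capture product in other capture product plus target at 0.50 s
* share of other capture product in other capture product plus target at 10 s
* share of other capture product in other capture product plus target at 4.0 min

**Main step.** Take first substrate going to target with first nucleophile, and nothing else. Target then reaches 95.0% of the substrate charged, first nucleophile being the limiting reagent, and the share is nil.

**Second branch.** Add second nucleophile, competing with first nucleophile for substrate and giving other capture product. In the south-west run that product nearly levels at 22.1%. Set against the rest of the substrate and divided by the charge ratio, this reads as a selectivity factor of 0.168. The flask's charges then give a share of 15.7%. That is our figure for 0.50 s, and also our final amount of other capture product.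

**Target loss.** Now add the loss of target, which we assign to second nucleophile. Each substrate then costs one second nucleophile by either road. The flask keeps 0.0100 M and south-west 0.120 M: this is the surplus, the charge of second nucleophile minus the charge of substrate. Once substrate is gone, [second nucleophile] equals the surplus plus [target].

In south-west the surplus exceeds target at 15.0 s, so the decay looks pseudo-first-order. Integrating from 15.0 s to 25.0 s reads a rate constant of 0.583 M⁻¹ s⁻¹.

In the flask the surplus is far less than the target formed, so target and second nucleophile fall together, second-order, in a slow tail. We reckon 0.00328 M of target at 4.0 min, hence a share of 90.5%. At 10 s we expect a share between 15.7% and the south-west reading of 44.6%, since the flask holds less second nucleophile.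

**Forecast, result.** The forecast gave 35%, 45% and 45%, and said of the last that “the range is wide”. The flask gives 11.8%, 27.3% and 95.0%, so our first figure stands 3.9 points high and our last 4.5 points low.

    substrate ⇌ open intermediate (K = 0.151, k = 0.235 s⁻¹)
    open intermediate + capture agent → trapped intermediate (k = 0.316 M⁻¹ s⁻¹)
    first nucleophile + open intermediate → target (k = 93.2 M⁻¹ s⁻¹)
    second nucleophile + target → over-reaction product (k = 0.776 M⁻¹ s⁻¹)
    second nucleophile + open intermediate → other capture product (k = 10.5 M⁻¹ s⁻¹)

**What ran.** In the flask, half the turnover to target up to 4.0 min was done by 0.0528 min and half the turnover to over-reaction product by 0.194 min; at 0.400 min substrate stood at 1.37%, target at 21.4% and over-reaction product at 60.9%. Target then crept down to 0.862% at 4.00 min, and second nucleophile stood at 0.0104 M by 40.0 min, close to the surplus. A neighbour flask with 0.50 M of substrate has a surplus of −0.290 M: at 4.00 min its second nucleophile is 0%, its target 22.3%, and its share 54.1%.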